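**Strategy.** Everything rests on cutting C7–C11 and C11=C13 of the cis-fused α-methylene γ-lactone (O6–C12–C11–C7–C6), in which C11 sits on C7 directly beside the oxygen-bearing C8. A phosphonoacetate bound to O6 opens a trans C7–C8 epoxide at C7, and the α-phosphono lactone so formed is methylenated with formaldehyde in the same flask: one operation closes the lactone, sets C7 by inversion and frees the C8 hydroxyl for the tiglate. The precursor is a syn epoxy phosphonoacetate flanked by a Z allylic silyl ether (C3–C5) and a silylated tertiary propargylic carbinol (C10) drawn from (R)-citramalic acid. The ten-membered ring is closed last, at C2–C3.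

Key step: step 13

Remarks on the chemistry:
- Locants C1–C15 are those of the target: ring C1–C10, lactone carbons C11–C13, C14 on C10, C15 on C4. TBS = tert-butyldimethylsilyl.
- Assumption: the target is made as the open C3 ketone/C10 alcohol that is drawn; a possible equilibrium with its C3,C10 hemiketal is a property of the compound and is left aside.

Step 1
Reactants: 1 (R)-citramalic acid
Product: 2 [(4R)-2,2,4-trimethyl-5-oxo-1,3-dioxolan-4-yl]acetic acid
Conditions: Me2C(OMe)2, TsOH (cat.), CH2Cl2, rt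
Reagents that add atoms: 2,2-dimethoxypropane, COC(C)(C)OC
Why: Acid-catalysed acetalisation ties the tertiary hydroxyl and its neighbouring carboxyl into a five-membered dioxolanone, so that only the CH2-bound carboxyl (the later C8) stays free and the C10 stereocenter is not touched.

Step 2
Reactants: 2 [(4R)-2,2,4-trimethyl-5-oxo-1,3-dioxolan-4-yl]acetic acid
Product: 4 (3R)-3-hydroxy-3-methyloxolan-2-one, via hydroxyethyl dioxolanone 3 (not isolated)
Conditions: BH3·SMe2, THF, 0 °C → rt; MeOH; then TsOH (cat.), CH2Cl2, rt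
Reagents that add atoms: none
Why: Chemoselective borane reduction of the free carboxylic acid beside the dioxolanone gives the primary alcohol, which on acid treatment translactonises to the γ-lactone with loss of acetone.

Step 3
Reactants: 4 (3R)-3-hydroxy-3-methyloxolan-2-one
Product: 5 (3R)-3-[(tert-butyldimethylsilyl)oxy]-3-methyloxolan-2-one
Conditions: TBSOTf, 2,6-lutidine, CH2Cl2, 0 °C → rt
Reagents that add atoms: tert-butyldimethylsilyl triflate, CC(C)(C)[Si](C)(C)OS(=O)(=O)C(F)(F)F
Why: Silylation of the tertiary alcohol with the silyl triflate and a hindered base gives a robust ether that does not migrate in the basic step 5 and stays on C10 until the last step.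

Step 4
Reactants: 5 (3R)-3-[(tert-butyldimethylsilyl)oxy]-3-methyloxolan-2-one
Product: 6 (3R)-3-[(tert-butyldimethylsilyl)oxy]-3-methyloxolan-2-ol (both anomers)
Conditions: i-Bu2AlH, CH2Cl2, −78 °C
Reagents that add atoms: none
Why: Partial reduction of the lactone stops at the lactol because the tetrahedral aluminate does not collapse at −78 °C.

Step 5
Reactants: 6 (3R)-3-[(tert-butyldimethylsilyl)oxy]-3-methyloxolan-2-ol
Product: 7 (3R)-3-[(tert-butyldimethylsilyl)oxy]-3-methylpent-4-yn-1-ol
Conditions: MeC(O)C(N2)P(O)(OMe)2, K2CO3, MeOH, 0 °C → rt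
Reagents that add atoms: dimethyl (1-diazo-2-oxopropyl)phosphonate, CC(=O)C(=[N+]=[N-])P(=O)(OC)OC
Why: Seyferth–Gilbert homologation in the Ohira–Bestmann variant converts the open hydroxy aldehyde form of the lactol into the terminal alkyne C1≡C2 under carbonate conditions that leave the quaternary center alone.

Step 6
Reactants: 7 (3R)-3-[(tert-butyldimethylsilyl)oxy]-3-methylpent-4-yn-1-ol
Product: 8 (3R)-3-[(tert-butyldimethylsilyl)oxy]-3-methylpent-4-ynal
Conditions: Dess–Martin periodinane, NaHCO3, CH2Cl2, 0 °C → rt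
Reagents that add atoms: none
Why: Buffered Dess–Martin oxidation takes the primary alcohol to the aldehyde without β-elimination of the silyloxy group.

Step 7
Reactants: 8 (3R)-3-[(tert-butyldimethylsilyl)oxy]-3-methylpent-4-ynal
Product: 9 (2E,5R)-5-[(tert-butyldimethylsilyl)oxy]-5-methylhept-2-en-6-ynal
Conditions: Ph3P=CHCHO, toluene, 80 °C
Reagents that add atoms: (triphenylphosphoranylidene)acetaldehyde, O=CC=P(c1ccccc1)(c1ccccc1)c1ccccc1
Why: Wittig olefination with the stabilised formylmethylene ylide adds C6 and C7 and should give the E enal.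

Step 8
Reactants: 10 propargyl alcohol
Product: 12 (2Z)-3-iodo-2-methylprop-2-en-1-ol, via alkenylmagnesium alkoxide 11 (not isolated)
Conditions: MeMgBr, CuI (cat.), THF, −10 °C → rt; then I2, −10 °C
Reagents that add atoms: methylmagnesium bromide, C[Mg]Br; iodine, II
Why: CuI-catalysed carbomagnesiation of the magnesium alkoxide delivers methyl to the internal alkyne carbon and magnesium to the terminal one in an anti sense through a five-membered chelate, and iodinolysis with retention gives the Z iodide.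

Step 9
Reactants: 12 (2Z)-3-iodo-2-methylprop-2-en-1-ol
Product: 13 tert-butyl{[(2Z)-3-iodo-2-methylprop-2-en-1-yl]oxy}dimethylsilane
Conditions: TBSCl, imidazole, CH2Cl2, rt
Reagents that add atoms: tert-butyldimethylsilyl chloride, CC(C)(C)[Si](C)(C)Cl
Why: Standard silylation of the primary allylic alcohol gives an ether that can later be cleaved selectively beside the tertiary silyl ether at C10.

Step 10
Reactants: 13 tert-butyl{[(2Z)-3-iodo-2-methylprop-2-en-1-yl]oxy}dimethylsilane, 9 (2E,5R)-5-[(tert-butyldimethylsilyl)oxy]-5-methylhept-2-en-6-ynal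
Product: 16 (2Z,5E,8R)-1,8-bis[(tert-butyldimethylsilyl)oxy]-2,8-dimethyldeca-2,5-dien-9-yn-4-ol (both C4 epimers), via alkenyllithium 14 (not isolated), via alkenylmagnesium bromide 15 (not isolated)
Conditions: 13, t-BuLi, Et2O, −78 °C; MgBr2·OEt2; then 9, −78 °C
Reagents that add atoms: none
Why: Iodine–lithium exchange with retention of the alkene geometry, transmetalation to the less basic magnesium reagent and 1,2-addition to the enal should form C5–C6 faster than the terminal alkyne is deprotonated at −78 °C; C6 (C4 of 16) is formed without control and both epimers are carried on.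

Step 11
Reactants: 16 (2Z,5E,8R)-1,8-bis[(tert-butyldimethylsilyl)oxy]-2,8-dimethyldeca-2,5-dien-9-yn-4-ol (both C4 epimers)
Product: 17 (1R,2Z)-4-[(tert-butyldimethylsilyl)oxy]-1-{(2R,3R)-3-[(2R)-2-[(tert-butyldimethylsilyl)oxy]-2-methylbut-3-yn-1-yl]oxiran-2-yl}-3-methylbut-2-en-1-ol (anti epoxy alcohol)
Conditions: Ti(OiPr)4, D-(−)-diisopropyl tartrate, t-BuOOH (0.6 equiv), 4 Å MS, CH2Cl2, −20 °C
Reagents that add atoms: tert-butyl hydroperoxide, CC(C)(C)OO
Why: Sharpless asymmetric epoxidation under kinetic-resolution conditions: with the D-(−)-tartrate only the (4S) epimer of 16 is matched for the E-disubstituted C7=C8 alkene and should give the anti (erythro) epoxy alcohol with C7 and C8 set by the reagent, while the Z-substituted C4=C5 alkene and the (4R) epimer react much more slowly and are separated.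

Step 12
Reactants: 17 anti epoxy alcohol, 18 diethylphosphonoacetic acid
Product: 19 (1S,2Z)-4-[(tert-butyldimethylsilyl)oxy]-1-{(2S,3R)-3-[(2R)-2-[(tert-butyldimethylsilyl)oxy]-2-methylbut-3-yn-1-yl]oxiran-2-yl}-3-methylbut-2-en-1-yl (diethoxyphosphoryl)acetate (syn epoxy phosphonoacetate)
Conditions: PPh3, DIAD, THF, 0 °C → rt
Reagents that add atoms: none
Why: Mitsunobu esterification displaces the activated C6 hydroxyl by the carboxylate in an SN2 sense, so it inverts C6 (anti to syn) and installs the phosphonoacetate in the same step.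

Step 13
Reactants: 19 syn epoxy phosphonoacetate, 20 formaldehyde (used as paraformaldehyde)
Product: 22 (4R,5S)-4-{(1R,3R)-3-[(tert-butyldimethylsilyl)oxy]-1-hydroxy-3-methylpent-4-yn-1-yl}-5-{(1Z)-3-[(tert-butyldimethylsilyl)oxy]-2-methylprop-1-en-1-yl}-3-methylideneoxolan-2-one, via α-phosphono lactone 21 (not isolated)
Conditions: LiCl, DBU, MeCN, 0 → 40 °C; then (CH2O)n, rt
Reagents that add atoms: none
Why: LiCl/DBU generates the lithium-chelated phosphonoacetate carbanion, which attacks C7 from the side opposite to the epoxide oxygen (SN2) and forms C7–C11; the C8 alkoxide is protonated at once by the more acidic α-phosphono lactone 21, whose anion then undergoes Horner–Wadsworth–Emmons olefination with formaldehyde to give C11=C13. The closest known reactions are the opening of 2,3-epoxy alcohol derivatives at the carbinol-side carbon by nucleophiles tethered to that oxygen, the cyclisation of epoxides with tethered stabilised carbanions, and the methylenation of α-phosphono lactones under Masamune–Roush conditions. The γ-lactone is closed in the 5-exo-tet mode. C7 is the only new stereocenter and is fixed by inversion of the epoxide carbon, while C6 and C8 are carried over, so the syn trans-epoxy ester can only give the cis-fused lactone. The step needs attack at C7 instead of 6-endo attack at C8, which the short ester tether and the backside trajectory favour, and it needs ring closure before olefination, which is secured by adding formaldehyde only after 19 is consumed. The liberated C8 hydroxyl is the only free one and is acylated in the next step before it can shift the lactone to O8.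

Step 14
Reactants: 22 α-methylene lactone alcohol, 23 tiglic acid
Product: 25 (1R,3R)-3-[(tert-butyldimethylsilyl)oxy]-1-{(2S,3R)-2-[(1Z)-3-[(tert-butyldimethylsilyl)oxy]-2-methylprop-1-en-1-yl]-4-methylidene-5-oxooxolan-3-yl}-3-methylpent-4-yn-1-yl (2E)-2-methylbut-2-enoate, via mixed tiglic 2,4,6-trichlorobenzoic anhydride 24 (not isolated)
Conditions: 23, 2,4,6-Cl3C6H2COCl, Et3N, toluene, rt; then 22, DMAP, rt
Reagents that add atoms: none
Why: Yamaguchi esterification through the mixed anhydride acylates the hindered secondary C8 alcohol without isomerising the tiglate and blocks any lactone migration.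

Step 15
Reactants: 25 tiglate with terminal alkyne
Product: 26 (1R,3R)-3-[(tert-butyldimethylsilyl)oxy]-1-{(2S,3R)-2-[(1Z)-3-[(tert-butyldimethylsilyl)oxy]-2-methylprop-1-en-1-yl]-4-methylidene-5-oxooxolan-3-yl}-5-iodo-3-methylpent-4-yn-1-yl (2E)-2-methylbut-2-enoate
Conditions: NIS, AgNO3 (cat.), acetone, rt, dark
Reagents that add atoms: N-iodosuccinimide, O=C1CCC(=O)N1I
Why: Silver-catalysed iodination of the terminal alkyne C–H through the silver acetylide gives the 1-iodoalkyne and leaves the alkenes untouched.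

Step 16
Reactants: 26 iodoalkyne
Product: 28 (1R,3R,4Z)-3-[(tert-butyldimethylsilyl)oxy]-1-{(2S,3R)-2-[(1Z)-3-[(tert-butyldimethylsilyl)oxy]-2-methylprop-1-en-1-yl]-4-methylidene-5-oxooxolan-3-yl}-5-iodo-3-methylpent-4-en-1-yl (2E)-2-methylbut-2-enoate, via α-iodoalkenylborane 27 (not isolated)
Conditions: Cy2BH (from BH3·SMe2 and cyclohexene), THF, 0 °C; then AcOH, rt
Reagents that add atoms: none
Why: Syn hydroboration of the 1-iodoalkyne with one equivalent of a hindered dialkylborane places boron on the iodine-bearing carbon, and protonolysis of the C–B bond by acetic acid with retention gives the Z iodoalkene.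

Step 17
Reactants: 28 Z iodoalkene
Product: 29 (1R,3R,4Z)-3-[(tert-butyldimethylsilyl)oxy]-1-{(2S,3R)-2-[(1Z)-3-hydroxy-2-methylprop-1-en-1-yl]-4-methylidene-5-oxooxolan-3-yl}-5-iodo-3-methylpent-4-en-1-yl (2E)-2-methylbut-2-enoate
Conditions: HF·pyridine, pyridine, THF, 0 °C
Reagents that add atoms: none
Why: Buffered fluoride cleaves the unhindered primary allylic silyl ether much faster than the tertiary one at C10.

Step 18
Reactants: 29 allylic alcohol
Product: 30 (1R,3R,4Z)-3-[(tert-butyldimethylsilyl)oxy]-5-iodo-3-methyl-1-{(2S,3R)-4-methylidene-2-[(1Z)-2-methyl-3-oxoprop-1-en-1-yl]-5-oxooxolan-3-yl}pent-4-en-1-yl (2E)-2-methylbut-2-enoate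
Conditions: MnO2, CH2Cl2, rt
Reagents that add atoms: none
Why: MnO2 oxidises only the allylic alcohol and, being neutral, should keep the Z geometry of C4=C5.

Step 19
Reactants: 30 Z enal with Z iodoalkene
Product: 32 (6S,7R,8R,10R)-10-[(tert-butyldimethylsilyl)oxy]-3-hydroxy-8-[(2E)-2-methylbut-2-enoyloxy]germacra-1(2)Z,4(5)Z,11(13)-trien-12,6-olide (both C3 epimers), via alkenylchromium dichloride 31 (not isolated)
Conditions: CrCl2, NiCl2 (cat.), DMSO, rt, high dilution
Reagents that add atoms: none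
Why: Intramolecular Nozaki–Hiyama–Kishi reaction: zerovalent nickel inserts into the C–I bond, transmetalation gives the alkenyl species of trivalent chromium, and this adds chemoselectively to the aldehyde to form C2–C3 with the Z geometry retained; the new C3 carbinol is formed without control and is erased in the next step.

Step 20
Reactants: 32 macrocyclic allylic alcohol
Product: 33 (6S,7R,8R,10R)-10-[(tert-butyldimethylsilyl)oxy]-8-[(2E)-2-methylbut-2-enoyloxy]-3-oxogermacra-1(2)Z,4(5)Z,11(13)-trien-12,6-olide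
Conditions: Dess–Martin periodinane, NaHCO3, CH2Cl2, 0 °C
Reagents that add atoms: none
Why: Dess–Martin oxidation of the doubly allylic alcohol gives the cross-conjugated dienone and removes the C3 stereocenter.

Step 21
Reactants: 33 silylated dienone
Product: 34 (3aR,4R,6R,7Z,10Z,11aS)-6-hydroxy-6,10-dimethyl-3-methylidene-2,9-dioxo-3a,4,5,11a-tetrahydrocyclodeca[b]furan-4-yl (2E)-2-methylbut-2-enoate (target)
Conditions: HF·pyridine, THF, 0 °C → rt
Reagents that add atoms: none
Why: Fluoride cleavage of the tertiary silyl ether under buffered, non-basic conditions should spare the methylene lactone, the tiglate and the dienone.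

**Compound list**

1 | (R)-citramalic acid | C[C@@](O)(CC(=O)O)C(=O)O | starting material
2 | [(4R)-2,2,4-trimethyl-5-oxo-1,3-dioxolan-4-yl]acetic acid | C[C@@]1(CC(=O)O)C(=O)OC(C)(C)O1 | intermediate
3 | (5R)-5-(2-hydroxyethyl)-2,2,5-trimethyl-1,3-dioxolan-4-one (formed in the flask) | C[C@@]1(CCO)C(=O)OC(C)(C)O1 | intermediate
4 | (3R)-3-hydroxy-3-methyloxolan-2-one | C[C@@]1(O)CCOC1=O | intermediate
5 | (3R)-3-[(tert-butyldimethylsilyl)oxy]-3-methyloxolan-2-one | C[C@@]1(O[Si](C)(C)C(C)(C)C)CCOC1=O | intermediate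
6 | (3R)-3-[(tert-butyldimethylsilyl)oxy]-3-methyloxolan-2-ol, both anomers | C[C@@]1(O[Si](C)(C)C(C)(C)C)CCOC1O | intermediate
7 | (3R)-3-[(tert-butyldimethylsilyl)oxy]-3-methylpent-4-yn-1-ol | OCC[C@@](C)(O[Si](C)(C)C(C)(C)C)C#C | intermediate
8 | (3R)-3-[(tert-butyldimethylsilyl)oxy]-3-methylpent-4-ynal | O=CC[C@@](C)(O[Si](C)(C)C(C)(C)C)C#C | intermediate
9 | (2E,5R)-5-[(tert-butyldimethylsilyl)oxy]-5-methylhept-2-en-6-ynal | O=C/C=C/C[C@@](C)(O[Si](C)(C)C(C)(C)C)C#C | intermediate
10 | propargyl alcohol | C#CCO | starting material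
11 | bromomagnesium (2Z)-3-(bromomagnesio)-2-methylprop-2-en-1-olate (formed in the flask) | Br[Mg]/C=C(/C)CO[Mg]Br | intermediate
12 | (2Z)-3-iodo-2-methylprop-2-en-1-ol | I/C=C(/C)CO | intermediate
13 | tert-butyl{[(2Z)-3-iodo-2-methylprop-2-en-1-yl]oxy}dimethylsilane | I/C=C(/C)CO[Si](C)(C)C(C)(C)C | intermediate
14 | {(1Z)-3-[(tert-butyldimethylsilyl)oxy]-2-methylprop-1-en-1-yl}lithium (formed in the flask) | [Li]/C=C(/C)CO[Si](C)(C)C(C)(C)C | intermediate
15 | {(1Z)-3-[(tert-butyldimethylsilyl)oxy]-2-methylprop-1-en-1-yl}magnesium bromide (formed in the flask) | Br[Mg]/C=C(/C)CO[Si](C)(C)C(C)(C)C | intermediate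
16 | (2Z,5E,8R)-1,8-bis[(tert-butyldimethylsilyl)oxy]-2,8-dimethyldeca-2,5-dien-9-yn-4-ol, both C4 epimers | OC(/C=C(/C)CO[Si](C)(C)C(C)(C)C)/C=C/C[C@@](C)(O[Si](C)(C)C(C)(C)C)C#C | intermediate
17 | (1R,2Z)-4-[(tert-butyldimethylsilyl)oxy]-1-{(2R,3R)-3-[(2R)-2-[(tert-butyldimethylsilyl)oxy]-2-methylbut-3-yn-1-yl]oxiran-2-yl}-3-methylbut-2-en-1-ol (anti epoxy alcohol) | O[C@H](/C=C(/C)CO[Si](C)(C)C(C)(C)C)[C@H]1O[C@@H]1C[C@@](C)(O[Si](C)(C)C(C)(C)C)C#C | intermediate
18 | diethylphosphonoacetic acid | CCOP(=O)(CC(=O)O)OCC | starting material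
19 | (1S,2Z)-4-[(tert-butyldimethylsilyl)oxy]-1-{(2S,3R)-3-[(2R)-2-[(tert-butyldimethylsilyl)oxy]-2-methylbut-3-yn-1-yl]oxiran-2-yl}-3-methylbut-2-en-1-yl (diethoxyphosphoryl)acetate (syn epoxy phosphonoacetate) | CCOP(=O)(OCC)CC(=O)O[C@@H](/C=C(/C)CO[Si](C)(C)C(C)(C)C)[C@H]1O[C@@H]1C[C@@](C)(O[Si](C)(C)C(C)(C)C)C#C | intermediate
20 | formaldehyde | C=O | starting material
21 | diethyl [(4R,5S)-4-{(1R,3R)-3-[(tert-butyldimethylsilyl)oxy]-1-hydroxy-3-methylpent-4-yn-1-yl}-5-{(1Z)-3-[(tert-butyldimethylsilyl)oxy]-2-methylprop-1-en-1-yl}-2-oxooxolan-3-yl]phosphonate, C3 epimers (formed in the flask) | CCOP(=O)(OCC)C1C(=O)O[C@@H](/C=C(/C)CO[Si](C)(C)C(C)(C)C)[C@H]1[C@H](O)C[C@@](C)(O[Si](C)(C)C(C)(C)C)C#C | intermediate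
22 | (4R,5S)-4-{(1R,3R)-3-[(tert-butyldimethylsilyl)oxy]-1-hydroxy-3-methylpent-4-yn-1-yl}-5-{(1Z)-3-[(tert-butyldimethylsilyl)oxy]-2-methylprop-1-en-1-yl}-3-methylideneoxolan-2-one | C=C1C(=O)O[C@@H](/C=C(/C)CO[Si](C)(C)C(C)(C)C)[C@H]1[C@H](O)C[C@@](C)(O[Si](C)(C)C(C)(C)C)C#C | intermediate
23 | tiglic acid | C/C=C(\C)C(=O)O | starting material
24 | (2E)-2-methylbut-2-enoic 2,4,6-trichlorobenzoic anhydride (formed in the flask) | C/C=C(\C)C(=O)OC(=O)c1c(Cl)cc(Cl)cc1Cl | intermediate
25 | (1R,3R)-3-[(tert-butyldimethylsilyl)oxy]-1-{(2S,3R)-2-[(1Z)-3-[(tert-butyldimethylsilyl)oxy]-2-methylprop-1-en-1-yl]-4-methylidene-5-oxooxolan-3-yl}-3-methylpent-4-yn-1-yl (2E)-2-methylbut-2-enoate | C=C1C(=O)O[C@@H](/C=C(/C)CO[Si](C)(C)C(C)(C)C)[C@H]1[C@H](OC(=O)/C(C)=C/C)C[C@@](C)(O[Si](C)(C)C(C)(C)C)C#C | intermediate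
26 | the 5-iodopent-4-ynyl analogue of 25 (iodoalkyne at C1≡C2) | C=C1C(=O)O[C@@H](/C=C(/C)CO[Si](C)(C)C(C)(C)C)[C@H]1[C@H](OC(=O)/C(C)=C/C)C[C@@](C)(O[Si](C)(C)C(C)(C)C)C#CI | intermediate
27 | (Z)-α-iodoalkenyl(dicyclohexyl)borane from 26, boron and iodine on C2 (formed in the flask) | C=C1C(=O)O[C@@H](/C=C(/C)CO[Si](C)(C)C(C)(C)C)[C@H]1[C@H](OC(=O)/C(C)=C/C)C[C@@](C)(O[Si](C)(C)C(C)(C)C)/C=C(\I)B(C1CCCCC1)C1CCCCC1 | intermediate
28 | (1R,3R,4Z)-3-[(tert-butyldimethylsilyl)oxy]-1-{(2S,3R)-2-[(1Z)-3-[(tert-butyldimethylsilyl)oxy]-2-methylprop-1-en-1-yl]-4-methylidene-5-oxooxolan-3-yl}-5-iodo-3-methylpent-4-en-1-yl (2E)-2-methylbut-2-enoate | C=C1C(=O)O[C@@H](/C=C(/C)CO[Si](C)(C)C(C)(C)C)[C@H]1[C@H](OC(=O)/C(C)=C/C)C[C@@](C)(O[Si](C)(C)C(C)(C)C)/C=C\I | intermediate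
29 | (1R,3R,4Z)-3-[(tert-butyldimethylsilyl)oxy]-1-{(2S,3R)-2-[(1Z)-3-hydroxy-2-methylprop-1-en-1-yl]-4-methylidene-5-oxooxolan-3-yl}-5-iodo-3-methylpent-4-en-1-yl (2E)-2-methylbut-2-enoate | C=C1C(=O)O[C@@H](/C=C(/C)CO)[C@H]1[C@H](OC(=O)/C(C)=C/C)C[C@@](C)(O[Si](C)(C)C(C)(C)C)/C=C\I | intermediate
30 | (1R,3R,4Z)-3-[(tert-butyldimethylsilyl)oxy]-5-iodo-3-methyl-1-{(2S,3R)-4-methylidene-2-[(1Z)-2-methyl-3-oxoprop-1-en-1-yl]-5-oxooxolan-3-yl}pent-4-en-1-yl (2E)-2-methylbut-2-enoate | C=C1C(=O)O[C@@H](/C=C(/C)C=O)[C@H]1[C@H](OC(=O)/C(C)=C/C)C[C@@](C)(O[Si](C)(C)C(C)(C)C)/C=C\I | intermediate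
31 | (Z)-alkenylchromium dichloride from 30, CrCl2 in place of iodine on C2 (formed in the flask) | C=C1C(=O)O[C@@H](/C=C(/C)C=O)[C@H]1[C@H](OC(=O)/C(C)=C/C)C[C@@](C)(O[Si](C)(C)C(C)(C)C)/C=C\[Cr](Cl)Cl | intermediate
32 | (6S,7R,8R,10R)-10-[(tert-butyldimethylsilyl)oxy]-3-hydroxy-8-[(2E)-2-methylbut-2-enoyloxy]germacra-1(2)Z,4(5)Z,11(13)-trien-12,6-olide, both C3 epimers | C=C1C(=O)O[C@H]2/C=C(/C)C(O)/C=C\[C@](C)(O[Si](C)(C)C(C)(C)C)C[C@@H](OC(=O)/C(C)=C/C)[C@@H]12 | intermediate
33 | (6S,7R,8R,10R)-10-[(tert-butyldimethylsilyl)oxy]-8-[(2E)-2-methylbut-2-enoyloxy]-3-oxogermacra-1(2)Z,4(5)Z,11(13)-trien-12,6-olide | C=C1C(=O)O[C@H]2/C=C(/C)C(=O)/C=C\[C@](C)(O[Si](C)(C)C(C)(C)C)C[C@@H](OC(=O)/C(C)=C/C)[C@@H]12 | intermediate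
34 | (3aR,4R,6R,7Z,10Z,11aS)-6-hydroxy-6,10-dimethyl-3-methylidene-2,9-dioxo-3a,4,5,11a-tetrahydrocyclodeca[b]furan-4-yl (2E)-2-methylbut-2-enoate | C=C1C(=O)O[C@H]2/C=C(/C)C(=O)/C=C\[C@](C)(O)C[C@@H](OC(=O)/C(C)=C/C)[C@@H]12 | target

**Step count.** Total: 21 steps. Longest linear sequence: 19 steps (steps 1–7 and 10–21, from 1 to 34); steps 8 and 9 make the second fragment.

**The three steps most likely to fail**

Step 13. The carbanion has to reach C7 through an ester that must leave its preferred Z conformation, so ring closure may be slower than loss of the phosphonate by other paths: olefination of the open-chain ester once formaldehyde is present, attack at C8, or shift of the lactone to O8 by the C8 alkoxide. The fallback gives up the phosphonate and the olefination in favour of a malonate alkylation followed by decarboxylative methylenation. It sets out from 17: Mitsunobu esterification with allyl hydrogen malonate (PPh3, DIAD) should give, with inversion at C6, the syn epoxy allyl malonate F1. The more nucleophilic malonate anion (NaH, THF) would open the epoxide at C7 to the α-allyloxycarbonyl lactone F2, which can be isolated because no aldehyde is in the flask. Removal of the allyl ester (Pd(PPh3)4, morpholine) would give the α-carboxy lactone F3, and a decarboxylative Mannich methylenation (aqueous CH2O, Et2NH, then NaOAc/AcOH) comes back to the route at 22.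

Step 19. Closure of the ten-membered ring competes with intermolecular coupling, and the Z-alkenyl metal species may lose its geometry or be protonated before it reaches the aldehyde. The fallback closes the ring at C1=C2 by ring-closing metathesis instead. It sets out from 25: semi-hydrogenation of the terminal alkyne (Pd/CaCO3 poisoned with Pb(OAc)2, quinoline, one equivalent of H2) would give the C10 vinyl compound F4. Selective cleavage of the primary silyl ether (HF·pyridine, pyridine) would give the allylic alcohol F5, MnO2 the Z enal F6, and addition of CH2=CHMgBr at −78 °C the divinyl carbinol F7 as a C3 epimer mixture. Metathesis of the two monosubstituted vinyl groups (second-generation Hoveyda–Grubbs catalyst, high dilution), in which the medium ring should favour the Z alkene, comes back to the route at 32.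

Step 16. The borane may also add to the exocyclic C11=C13 double bond of the lactone, or protonolysis of the alkenylborane may stay incomplete. The fallback masks the methylene lactone before the reduction. It sets out from 26: conjugate addition of dimethylamine should give the amino lactone F8. With the enoate gone, the iodoalkyne can be reduced with an excess of diimide (2-nitrobenzenesulfonyl hydrazide, Et3N) to the Z iodoalkene F9. Quaternisation with MeI gives the ammonium iodide F10, and elimination with NaHCO3 restores C11=C13 and comes back to the route at 28.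

**Further compounds**

F1 | step 13 | syn epoxy allyl malonate (allyl malonate in place of the phosphonoacetate of 19) | C=CCOC(=O)CC(=O)O[C@@H](/C=C(/C)CO[Si](C)(C)C(C)(C)C)[C@H]1O[C@@H]1C[C@@](C)(O[Si](C)(C)C(C)(C)C)C#C
F2 | step 13 | α-allyloxycarbonyl cis-lactone with free C8 hydroxyl, C11 epimers | C=CCOC(=O)C1C(=O)O[C@@H](/C=C(/C)CO[Si](C)(C)C(C)(C)C)[C@H]1[C@H](O)C[C@@](C)(O[Si](C)(C)C(C)(C)C)C#C
F3 | step 13 | α-carboxy cis-lactone with free C8 hydroxyl, C11 epimers | OC(=O)C1C(=O)O[C@@H](/C=C(/C)CO[Si](C)(C)C(C)(C)C)[C@H]1[C@H](O)C[C@@](C)(O[Si](C)(C)C(C)(C)C)C#C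
F4 | step 19 | C10 vinyl analogue of 25 | C=C1C(=O)O[C@@H](/C=C(/C)CO[Si](C)(C)C(C)(C)C)[C@H]1[C@H](OC(=O)/C(C)=C/C)C[C@@](C)(O[Si](C)(C)C(C)(C)C)C=C
F5 | step 19 | C3 primary allylic alcohol from F4 | C=C1C(=O)O[C@@H](/C=C(/C)CO)[C@H]1[C@H](OC(=O)/C(C)=C/C)C[C@@](C)(O[Si](C)(C)C(C)(C)C)C=C
F6 | step 19 | Z enal from F5 | C=C1C(=O)O[C@@H](/C=C(/C)C=O)[C@H]1[C@H](OC(=O)/C(C)=C/C)C[C@@](C)(O[Si](C)(C)C(C)(C)C)C=C
F7 | step 19 | divinyl carbinol from F6, C3 epimers | C=C1C(=O)O[C@@H](/C=C(/C)C(O)C=C)[C@H]1[C@H](OC(=O)/C(C)=C/C)C[C@@](C)(O[Si](C)(C)C(C)(C)C)C=C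
F8 | step 16 | dimethylamine adduct of 26 at C13, C11 epimers | CN(C)CC1C(=O)O[C@@H](/C=C(/C)CO[Si](C)(C)C(C)(C)C)[C@H]1[C@H](OC(=O)/C(C)=C/C)C[C@@](C)(O[Si](C)(C)C(C)(C)C)C#CI
F9 | step 16 | Z iodoalkene from F8, C11 epimers | CN(C)CC1C(=O)O[C@@H](/C=C(/C)CO[Si](C)(C)C(C)(C)C)[C@H]1[C@H](OC(=O)/C(C)=C/C)C[C@@](C)(O[Si](C)(C)C(C)(C)C)/C=C\I
F10 | step 16 | trimethylammonium iodide from F9, C11 epimers | C[N+](C)(C)CC1C(=O)O[C@@H](/C=C(/C)CO[Si](C)(C)C(C)(C)C)[C@H]1[C@H](OC(=O)/C(C)=C/C)C[C@@](C)(O[Si](C)(C)C(C)(C)C)/C=C\I.[I-]
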